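I begin with the easy step: J reacts with free D, and D bound as D.L does not appear in that step.

    L → Z (k1 = 0.010 s⁻¹)
    D + L ⇌ D.L, settled at all times (K2 = 6800 M⁻¹)
    J + D → L + E (k3 = 1.5 M⁻¹ s⁻¹)
    L + Q ⇌ L.Q (K4 = 1.5 × 10⁶ M⁻¹, k4 = 23 M⁻¹ s⁻¹)

J 10 mM; Q 3.00 mM (fed, over 30 s); D.L 11.0 mM; time 6.0 min

* part of the J that has reacted at 6.0 min
* share of the unused D that is free and not bound as D.L, at 6.0 min

The binding step is kept at balance, so I reckon with what the balance leaves free. At the start, D.L opens into equal amounts of D and L. Let s be the opened part of the D.L charge. For small s, the balance says that s squared, times K2, times the charge, equals one. This gives the free share, one over the root of K2 times the charge: s = 11.6%.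

As an assumption of this reckoning, I hold free D, the partner of J, at its starting level. The decay of J is then pseudo-first-order, with a rate constant of k3 times s times the charge, 0.114 min⁻¹. Held steady, this gives 49.7% of J reacted at 6.0 min, with a free share of 11.6%. I commit to these two numbers, and I do not follow Q, L and Z by hand.

The forecast gives 40% reacted (range 36% to 44%) and a free share of 10% (range 8.5% to 12%). Both are lower than my numbers. Its grounds include this: “each J consumed also releases L and removes D”.

The simulation gives 40.1% and 9.99%, inside both forecast ranges; a D.L charge of 8.02 mM or 14.7 mM moves c by 5 points, past its range. In this flask at 3.30 min, J has a half-life of 9.4 min by its step with D, longer than the 1.2 min of L by its step to Z. At 6.00 min, L goes to Z 260 times as fast as into L.Q, forward rate counted. Free D in this flask falls from 1.29 mM at 0.500 min to 0.699 mM at 6.00 min, and the free share then is 0.861 of s, which I reckoned for the start. In the neighbour flask with 27 mM of D.L, s for the start is 7.38%, and the simulation gives 6.54% at 6.00 min, which is 0.886 of it.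

(The numbers of this flask are made up; the rest is arithmetic.)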